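**Retrosynthetic overview**
1. Target 18 ⇐ anti-Markovnikov hydroboration–oxidation of the allyl group of erythro ether 16, so the side-chain alcohol is made last.
2. 16 ⇐ Mitsunobu inversion at the benzylic carbinol of threo alcohol 14; 14 ⇐ deoxygenation (tosylate, then hydride) of the primary hydroxyl of diol 12.
3. 12 ⇐ Evans syn aldol of aryloxyacetyl imide 7 with 3,4,5-trimethoxybenzaldehyde 8; this is the key C–C bond, between the carbinol carbon and the aryloxy-bearing carbon.
4. 7 ⇐ eugenol 1 + ethyl bromoacetate 2 + (S)-4-benzyl-2-oxazolidinone 5.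
5. No ring is formed: both benzene rings are bought (1 and 8), and the oxazolidinone ring is an auxiliary that is cleaved and recovered.

Assumption: bases, hydrides and activating agents are treated as unnumbered reagents; only the four purchased building blocks (1, 2, 5, 8) and the compounds made from them carry numbers.

The target is the erythro (1S,2R) isomer. The syn aldol delivers the (1R,2R) threo array with the aryloxy-bearing centre already correct, so the benzylic centre is inverted once, in step 8.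

**Step 1**
Reactants: 1 eugenol (4-allyl-2-methoxyphenol); 2 ethyl bromoacetate
Product: 3 ethyl 2-(4-allyl-2-methoxyphenoxy)acetate
Conditions: K2CO3 (1.5 equiv), acetone, reflux
Reagents that add atoms: none
Why: Williamson ether synthesis (SN2 of the phenoxide on an α-bromo ester); the mild carbonate base does not isomerise the allyl group.

**Step 2**
Reactants: 3 ethyl 2-(4-allyl-2-methoxyphenoxy)acetate
Product: 4 2-(4-allyl-2-methoxyphenoxy)acetic acid
Conditions: LiOH·H2O (2 equiv), THF/H2O 3:1, rt; then 1 M HCl to pH 2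
Reagents that add atoms: lithium hydroxide, [Li+].[OH-]
Why: ester saponification of an unhindered ethyl ester; the aryl ether and alkene are inert.

**Step 3**
Reactants: 4 2-(4-allyl-2-methoxyphenoxy)acetic acid; 5 (S)-4-benzyl-2-oxazolidinone
Product: 7 (S)-3-[2-(4-allyl-2-methoxyphenoxy)acetyl]-4-benzyloxazolidin-2-one, via mixed pivalic anhydride 6 (not isolated)
Conditions: PivCl (1.1 equiv), Et3N (2.5 equiv), THF, –20 °C; then LiCl (1.1 equiv), 5, –20 °C to rt
Reagents that add atoms: none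
Why: N-acylation of the oxazolidinone through a mixed anhydride; the nucleophile attacks the unhindered aryloxyacetyl carbonyl, not the pivaloyl one.

**Step 4**
Reactants: 7 (S)-3-[2-(4-allyl-2-methoxyphenoxy)acetyl]-4-benzyloxazolidin-2-one; 8 3,4,5-trimethoxybenzaldehyde
Product: 11 (S)-3-[(2S,3R)-2-(4-allyl-2-methoxyphenoxy)-3-hydroxy-3-(3,4,5-trimethoxyphenyl)propanoyl]-4-benzyloxazolidin-2-one, via Z-dibutylboron enolate 9 (not isolated), via dibutylboron aldolate 10 (not isolated)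
Conditions: Bu2BOTf (1.2 equiv), iPr2NEt (1.4 equiv), CH2Cl2, 0 °C; then 8 (1.2 equiv), –78 °C to 0 °C; pH 7 phosphate buffer, MeOH, 30% H2O2, 0 °C
Reagents that add atoms: none
Why: Evans syn aldol reaction: the Z-boron enolate adds to the non-enolisable aldehyde through a closed Zimmerman–Traxler chair on the face away from the benzyl group, setting C2 (S) and C3 (R) together as the 2,3-syn pair.

**Step 5**
Reactants: 11 (S)-3-[(2S,3R)-2-(4-allyl-2-methoxyphenoxy)-3-hydroxy-3-(3,4,5-trimethoxyphenyl)propanoyl]-4-benzyloxazolidin-2-one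
Product: 12 (1R,2R)-2-(4-allyl-2-methoxyphenoxy)-1-(3,4,5-trimethoxyphenyl)propane-1,3-diol
Conditions: LiBH4 (2 equiv), MeOH (2 equiv), THF, 0 °C; aq. NH4Cl
Reagents that add atoms: none
Why: reductive cleavage of the N-acyloxazolidinone to the primary alcohol with recovery of 5; no stereocentre is touched, and the C2 descriptor changes from S to R only because the CIP ranking of its neighbours changes.

**Step 6**
Reactants: 12 (1R,2R)-2-(4-allyl-2-methoxyphenoxy)-1-(3,4,5-trimethoxyphenyl)propane-1,3-diol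
Product: 13 (2R,3R)-2-(4-allyl-2-methoxyphenoxy)-3-hydroxy-3-(3,4,5-trimethoxyphenyl)propyl 4-methylbenzenesulfonate
Conditions: TsCl (1.1 equiv), pyridine, CH2Cl2, 0 to 4 °C
Reagents that add atoms: p-toluenesulfonyl chloride, Cc1ccc(cc1)S(Cl)(=O)=O
Why: chemoselective sulfonylation: the primary hydroxyl reacts far faster than the hindered secondary benzylic one.

**Step 7**
Reactants: 13 (2R,3R)-2-(4-allyl-2-methoxyphenoxy)-3-hydroxy-3-(3,4,5-trimethoxyphenyl)propyl 4-methylbenzenesulfonate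
Product: 14 (1R,2R)-2-(4-allyl-2-methoxyphenoxy)-1-(3,4,5-trimethoxyphenyl)propan-1-ol
Conditions: LiBHEt3 (3 equiv), THF, 0 °C to rt; aq. NH4Cl
Reagents that add atoms: none
Why: SN2 hydride displacement of a primary tosylate turns CH2OTs into the methyl group; both stereocentres are spectators and the allyl group is inert.

**Step 8**
Reactants: 14 (1R,2R)-2-(4-allyl-2-methoxyphenoxy)-1-(3,4,5-trimethoxyphenyl)propan-1-ol
Product: 15 (1S,2R)-2-(4-allyl-2-methoxyphenoxy)-1-(3,4,5-trimethoxyphenyl)propyl 4-nitrobenzoate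
Conditions: 4-nitrobenzoic acid (2 equiv), PPh3 (2 equiv), DIAD (2 equiv), THF, 0 °C to rt
Reagents that add atoms: 4-nitrobenzoic acid, OC(=O)c1ccc(cc1)[N+](=O)[O-]
Why: Mitsunobu reaction: SN2 attack of the acidic carboxylate on the alkoxyphosphonium inverts the benzylic centre from R to S, converting the threo array into the erythro one.

**Step 9**
Reactants: 15 (1S,2R)-2-(4-allyl-2-methoxyphenoxy)-1-(3,4,5-trimethoxyphenyl)propyl 4-nitrobenzoate
Product: 16 (1S,2R)-2-(4-allyl-2-methoxyphenoxy)-1-(3,4,5-trimethoxyphenyl)propan-1-ol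
Conditions: K2CO3 (0.2 equiv), MeOH, rt
Reagents that add atoms: none
Why: base-catalysed transesterification of the activated aryl ester by acyl–oxygen cleavage, so the carbinol configuration is retained.

**Step 10**
Reactants: 16 (1S,2R)-2-(4-allyl-2-methoxyphenoxy)-1-(3,4,5-trimethoxyphenyl)propan-1-ol
Product: 18 (1S,2R)-2-[4-(3-hydroxypropyl)-2-methoxyphenoxy]-1-(3,4,5-trimethoxyphenyl)propan-1-ol, via B-alkyl-9-BBN adduct 17 (not isolated)
Conditions: 9-BBN (3 equiv), THF, 0 °C to rt; then 3 M NaOH, 30% H2O2, 0 °C to rt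
Reagents that add atoms: hydrogen peroxide, OO
Why: hydroboration–oxidation: 9-BBN adds to the terminal alkene with anti-Markovnikov selectivity and the C–B bond is oxidised to the primary alcohol; excess reagent covers the free hydroxyl and no stereocentre is affected.

**Compound list**
1 | eugenol (4-allyl-2-methoxyphenol) | C=CCc1ccc(O)c(OC)c1 | starting material
2 | ethyl bromoacetate | CCOC(=O)CBr | starting material
3 | ethyl 2-(4-allyl-2-methoxyphenoxy)acetate | CCOC(=O)COc1ccc(CC=C)cc1OC | intermediate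
4 | 2-(4-allyl-2-methoxyphenoxy)acetic acid | OC(=O)COc1ccc(CC=C)cc1OC | intermediate
5 | (S)-4-benzyl-2-oxazolidinone | O=C1N[C@@H](Cc2ccccc2)CO1 | starting material
6 | 2-(4-allyl-2-methoxyphenoxy)acetic pivalic anhydride (formed in the flask) | CC(C)(C)C(=O)OC(=O)COc1ccc(CC=C)cc1OC | intermediate
7 | (S)-3-[2-(4-allyl-2-methoxyphenoxy)acetyl]-4-benzyloxazolidin-2-one | COc1cc(CC=C)ccc1OCC(=O)N1[C@@H](Cc2ccccc2)COC1=O | intermediate
8 | 3,4,5-trimethoxybenzaldehyde | COc1cc(C=O)cc(OC)c1OC | starting material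
9 | (S)-3-[(Z)-2-(4-allyl-2-methoxyphenoxy)-1-(dibutylboryloxy)vinyl]-4-benzyloxazolidin-2-one (formed in the flask) | COc1cc(CC=C)ccc1O/C=C(\OB(CCCC)CCCC)N1[C@@H](Cc2ccccc2)COC1=O | intermediate
10 | O-dibutylboryl aldolate of 11 (formed in the flask) | COc1cc(CC=C)ccc1O[C@H](C(=O)N1[C@@H](Cc2ccccc2)COC1=O)[C@H](OB(CCCC)CCCC)c1cc(OC)c(OC)c(OC)c1 | intermediate
11 | (S)-3-[(2S,3R)-2-(4-allyl-2-methoxyphenoxy)-3-hydroxy-3-(3,4,5-trimethoxyphenyl)propanoyl]-4-benzyloxazolidin-2-one | COc1cc(CC=C)ccc1O[C@H](C(=O)N1[C@@H](Cc2ccccc2)COC1=O)[C@H](O)c1cc(OC)c(OC)c(OC)c1 | intermediate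
12 | (1R,2R)-2-(4-allyl-2-methoxyphenoxy)-1-(3,4,5-trimethoxyphenyl)propane-1,3-diol | COc1cc(CC=C)ccc1O[C@H](CO)[C@H](O)c1cc(OC)c(OC)c(OC)c1 | intermediate
13 | (2R,3R)-2-(4-allyl-2-methoxyphenoxy)-3-hydroxy-3-(3,4,5-trimethoxyphenyl)propyl 4-methylbenzenesulfonate | COc1cc(CC=C)ccc1O[C@H](COS(=O)(=O)c1ccc(C)cc1)[C@H](O)c1cc(OC)c(OC)c(OC)c1 | intermediate
14 | (1R,2R)-2-(4-allyl-2-methoxyphenoxy)-1-(3,4,5-trimethoxyphenyl)propan-1-ol (threo) | COc1cc(CC=C)ccc1O[C@H](C)[C@H](O)c1cc(OC)c(OC)c(OC)c1 | intermediate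
15 | (1S,2R)-2-(4-allyl-2-methoxyphenoxy)-1-(3,4,5-trimethoxyphenyl)propyl 4-nitrobenzoate | COc1cc(CC=C)ccc1O[C@H](C)[C@@H](OC(=O)c1ccc(cc1)[N+](=O)[O-])c1cc(OC)c(OC)c(OC)c1 | intermediate
16 | (1S,2R)-2-(4-allyl-2-methoxyphenoxy)-1-(3,4,5-trimethoxyphenyl)propan-1-ol (erythro) | COc1cc(CC=C)ccc1O[C@H](C)[C@@H](O)c1cc(OC)c(OC)c(OC)c1 | intermediate
17 | 9-{3-[4-{[(1S,2R)-1-hydroxy-1-(3,4,5-trimethoxyphenyl)propan-2-yl]oxy}-3-methoxyphenyl]propyl}-9-borabicyclo[3.3.1]nonane (formed in the flask) | COc1cc(CCCB2[C@H]3CCC[C@@H]2CCC3)ccc1O[C@H](C)[C@@H](O)c1cc(OC)c(OC)c(OC)c1 | intermediate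
18 | (1S,2R)-2-[4-(3-hydroxypropyl)-2-methoxyphenoxy]-1-(3,4,5-trimethoxyphenyl)propan-1-ol (CID70695433) | COc1cc(CCCO)ccc1O[C@H](C)[C@@H](O)c1cc(OC)c(OC)c(OC)c1 | target

**Totals**
Total steps: 10. Longest linear sequence: 10 steps (1 → 18); 2, 5 and 8 are bought and enter directly.

**Steps most likely to fail, each with a fallback**

Step 4 (the aldol). The aryloxyacetyl boron enolate carries an extra ortho-methoxy donor and the aldehyde is electron-rich and slow, so conversion or syn selectivity may be poor. The fallback sets out from acid 4 and comes back at diol 12. Acid 4 is coupled with (S)-4-benzylthiazolidine-2-thione (DCC, cat. DMAP, CH2Cl2) to give (S)-3-[2-(4-allyl-2-methoxyphenoxy)acetyl]-4-benzylthiazolidine-2-thione F1. Its chlorotitanium enolate (TiCl4, iPr2NEt, N-methylpyrrolidinone, CH2Cl2, 0 °C) adds to 8 in the same syn sense to give (S)-3-[(2S,3R)-2-(4-allyl-2-methoxyphenoxy)-3-hydroxy-3-(3,4,5-trimethoxyphenyl)propanoyl]-4-benzylthiazolidine-2-thione F2. NaBH4 in THF/EtOH then cleaves the thioimide reductively, giving 12 directly.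

Step 7 (hydride displacement next to a free benzylic alkoxide). Oxetane closure, fragmentation to aldehyde plus enol ether, or S–O cleavage back to 12 may compete. The fallback sets out from tosylate 13 and comes back at 14. The benzylic hydroxyl is masked with TBSOTf and 2,6-lutidine (CH2Cl2, –78 to 0 °C) to give (2R,3R)-2-(4-allyl-2-methoxyphenoxy)-3-[(tert-butyldimethylsilyl)oxy]-3-(3,4,5-trimethoxyphenyl)propyl 4-methylbenzenesulfonate F3. With no alkoxide present, LiBHEt3 in THF displaces the tosylate to give tert-butyl{[(1R,2R)-2-(4-allyl-2-methoxyphenoxy)-1-(3,4,5-trimethoxyphenyl)propyl]oxy}dimethylsilane F4. Bu4NF in THF removes the silyl group to give 14.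

Step 8 (Mitsunobu at a hindered, electron-rich benzylic carbinol). Elimination to the enol ether or partial loss of inversion may occur. The fallback sets out from 14 and comes back at 16. Buffered Dess–Martin periodinane (NaHCO3, CH2Cl2, 0 °C) oxidises 14 without epimerising the α-centre to give (R)-2-(4-allyl-2-methoxyphenoxy)-1-(3,4,5-trimethoxyphenyl)propan-1-one F5. Zn(BH4)2 in Et2O at –20 °C then reduces the ketone under chelation control (zinc bridging the carbonyl and aryloxy oxygens, hydride entering past the small hydrogen) to the erythro alcohol 16.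

**Further compounds**
F1 | step 4 | (S)-3-[2-(4-allyl-2-methoxyphenoxy)acetyl]-4-benzylthiazolidine-2-thione | COc1cc(CC=C)ccc1OCC(=O)N1[C@@H](Cc2ccccc2)CSC1=S
F2 | step 4 | (S)-3-[(2S,3R)-2-(4-allyl-2-methoxyphenoxy)-3-hydroxy-3-(3,4,5-trimethoxyphenyl)propanoyl]-4-benzylthiazolidine-2-thione | COc1cc(CC=C)ccc1O[C@H](C(=O)N1[C@@H](Cc2ccccc2)CSC1=S)[C@H](O)c1cc(OC)c(OC)c(OC)c1
F3 | step 7 | (2R,3R)-2-(4-allyl-2-methoxyphenoxy)-3-[(tert-butyldimethylsilyl)oxy]-3-(3,4,5-trimethoxyphenyl)propyl 4-methylbenzenesulfonate | COc1cc(CC=C)ccc1O[C@H](COS(=O)(=O)c1ccc(C)cc1)[C@H](O[Si](C)(C)C(C)(C)C)c1cc(OC)c(OC)c(OC)c1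
F4 | step 7 | tert-butyl{[(1R,2R)-2-(4-allyl-2-methoxyphenoxy)-1-(3,4,5-trimethoxyphenyl)propyl]oxy}dimethylsilane | COc1cc(CC=C)ccc1O[C@H](C)[C@H](O[Si](C)(C)C(C)(C)C)c1cc(OC)c(OC)c(OC)c1
F5 | step 8 | (R)-2-(4-allyl-2-methoxyphenoxy)-1-(3,4,5-trimethoxyphenyl)propan-1-one | COc1cc(CC=C)ccc1O[C@H](C)C(=O)c1cc(OC)c(OC)c(OC)c1
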